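The ester C–O bond divides the target into a furyl diynol and a furyl diynoic acid. Everything rests on the unsymmetrical 1,3-diyne C5≡C6–C7≡C8 of the acyl chain: its C1–C6 half (ester end) and its C7–C19 half (the chain ending in a furan ring) are each one half of a symmetrical diyne made by oxidative dimerisation of a terminal alkyne. A molybdenum alkylidyne lets these two homodimers, a C12 diester and a C26 difuryl diyne, swap chain ends, which forms one triple bond (C5≡C6 or C7≡C8) of the mixed diyne in a single operation; no ring closes and both furan rings are spectators. Saponification and esterification with the diynol complete the route.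

Key step: step 6

Remark: the target has no stereocentre, so no step has to control configuration; the aryl group on the carbyne carbon of the catalyst is taken to be 4-methoxyphenyl. Furan is metalated once, in step 1, on a scale that serves both furan alkylations; the THF solution of the furyllithium is divided between steps 1 and 2, which are run on the same day.

Step 1
Reactants: 1 furan; 2 1,11-dibromoundecane
Product: 4 2-(11-bromoundecyl)furan, via 2-lithiofuran 3 (not isolated)
Conditions: n-BuLi, THF, −78 → 0 °C (batch sized for steps 1 and 2); one portion of the solution added to 2 (3 equiv), THF, 0 °C → rt; chromatography, excess 2 recovered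
Reagents that add atoms: n-butyllithium, [Li]CCCC (supplies the lithium of intermediate 3; nothing from it remains in 4)
Why: Furan is lithiated at C2 next to the ring oxygen and the furyllithium displaces one primary bromide in an SN2 alkylation, the excess of dibromide and the inverse addition being there to suppress a second substitution.

Step 2
Reactants: 3 2-lithiofuran (the second portion of the THF solution made in step 1, kept at 0 °C under argon); 5 1-bromo-4-chlorobutane
Product: 6 2-(4-chlorobutyl)furan
Conditions: 5 (1.0 equiv), THF, −78 °C → rt
Reagents that add atoms: none
Why: SN2 alkylation of 2-furyllithium, which is stable in THF at 0 °C for the hours needed, takes place at the bromide far faster than at the chloride, so the chlorobutyl chain should result without an excess of electrophile.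

Step 3
Reactants: 4 2-(11-bromoundecyl)furan
Product: 7 2-(tridec-12-yn-1-yl)furan
Conditions: LiC≡CH·H2NCH2CH2NH2 (1.5 equiv), DMSO, 10 °C → rt
Reagents that add atoms: lithium acetylide–ethylenediamine complex, [Li]C#C.NCCN
Why: SN2 alkynylation of a primary bromide by lithium acetylide in DMSO is a standard two-carbon chain extension that a 2-alkylfuran tolerates.

Step 4
Reactants: 7 2-(tridec-12-yn-1-yl)furan (two molecules are joined per molecule of product)
Product: 8 1,26-di(furan-2-yl)hexacosa-12,14-diyne
Conditions: CuCl (10 mol%), TMEDA (20 mol%), O2 (1 atm), acetone, rt; filtration through silica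
Reagents that add atoms: 2-(tridec-12-yn-1-yl)furan (the second molecule of 7), C#CCCCCCCCCCCCc1ccco1
Why: Glaser–Hay oxidative homocoupling joins the copper acetylides of two molecules of 7 to the symmetrical diyne, the two alkyne hydrogens ending up in water, under conditions that leave the furan rings untouched.

Step 5
Reactants: 9 methyl hex-5-ynoate (two molecules are joined per molecule of product)
Product: 10 dimethyl dodeca-5,7-diynedioate
Conditions: CuCl (10 mol%), TMEDA (20 mol%), O2 (1 atm), acetone, rt; filtration through silica
Reagents that add atoms: methyl hex-5-ynoate (the second molecule of 9), COC(=O)CCCC#C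
Why: The same Glaser–Hay homocoupling applies to this simple ester-bearing terminal alkyne, and the methyl ester is inert to the amine–copper system.

Step 6
Reactants: 10 dimethyl dodeca-5,7-diynedioate (4 equiv); 8 1,26-di(furan-2-yl)hexacosa-12,14-diyne (1 equiv)
Product: 11 methyl 19-(furan-2-yl)nonadeca-5,7-diynoate
Conditions: [Mo(≡CC6H4-4-OMe)(OSiPh3)3] (10 mol%), 5 Å MS, toluene, rt, argon; chromatography, recovered 8 and 10 resubmitted
Reagents that add atoms: none
Why: The hexavalent molybdenum alkylidyne adds across one triple bond of a diyne in a [2+2] cycloaddition with the metal on the alkyl-bearing carbon, and cycloreversion of the molybdacyclobutadiene releases a chain alkylidyne Mo≡C–CH2R; this adds in the same sense to the other homodimer, so that its carbyne carbon is joined to the inner alkynyl carbon and the mixed diyne leaves with one new triple bond (C5≡C6 when the ester-chain alkylidyne meets 8, C7≡C8 when the furyl-chain alkylidyne meets 10), one molecule of each homodimer giving two molecules of 11. The closest known reaction type is the cross-metathesis of symmetrical conjugated diynes with silanolate-supported tungsten or molybdenum alkylidynes. No ring closes and no stereocentre forms. The step needs diyne-to-diyne selectivity, which depends on the sense of metallacycle formation: both homodimers carry unbranched CH2 groups on the diyne termini, so the metal can reach the terminal carbon and the neighbouring alkynyl unit is passed on intact, without monoyne or triyne formation. The step also needs a favourable position of an otherwise statistical equilibrium, which the fourfold excess of the cheap diester 10 should provide for the furyl chain ends; esters and furans are tolerated by this catalyst, and 8, 11 and 10 differ enough in polarity to be separated and the homodimers equilibrated again.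

Step 7
Reactants: 11 methyl 19-(furan-2-yl)nonadeca-5,7-diynoate
Product: 13 19-(furan-2-yl)nonadeca-5,7-diynoic acid, via lithium 19-(furan-2-yl)nonadeca-5,7-diynoate 12 (not isolated)
Conditions: LiOH·H2O (3 equiv), THF/MeOH/H2O, 0 °C → rt; then cold 0.5 M HCl to pH 3–4
Reagents that add atoms: lithium hydroxide, [Li+].[OH-] (supplies the lithium of 12 and one carboxyl oxygen)
Why: Saponification of a methyl ester with aqueous hydroxide leaves the diyne and the furan alone, and the brief cold acidification is mild enough for a 2-alkylfuran.

Step 8
Reactants: 6 2-(4-chlorobutyl)furan
Product: 14 2-(hex-5-yn-1-yl)furan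
Conditions: LiC≡CH·H2NCH2CH2NH2 (1.5 equiv), NaI (20 mol%), DMSO, rt → 40 °C
Reagents that add atoms: lithium acetylide–ethylenediamine complex, [Li]C#C.NCCN
Why: SN2 alkynylation of the primary chloride by lithium acetylide in DMSO is assisted by Finkelstein exchange to the more reactive iodide.

Step 9
Reactants: 15 pent-4-yn-1-ol
Product: 16 5-bromopent-4-yn-1-ol
Conditions: NBS (1.1 equiv), AgNO3 (10 mol%), acetone, rt, dark
Reagents that add atoms: N-bromosuccinimide, O=C1CCC(=O)N1Br
Why: Silver-catalysed electrophilic bromination of a terminal alkyne tolerates the free primary alcohol, and placing the halogen on this partner keeps NBS away from the furan ring.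

Step 10
Reactants: 14 2-(hex-5-yn-1-yl)furan; 16 5-bromopent-4-yn-1-ol
Product: 17 11-(furan-2-yl)undeca-4,6-diyn-1-ol
Conditions: CuCl (10 mol%), NH2OH·HCl (30 mol%), 30% aq. n-BuNH2, Et2O, 0 °C, slow addition of 16
Reagents that add atoms: none
Why: In the Cadiot–Chodkiewicz coupling the copper acetylide of 14 attacks the bromoalkyne to give the unsymmetrical diyne, hydroxylamine keeps the copper monovalent, and neither the free alcohol nor the furan interferes.

Step 11
Reactants: 13 19-(furan-2-yl)nonadeca-5,7-diynoic acid; 17 11-(furan-2-yl)undeca-4,6-diyn-1-ol
Product: 18 11-(furan-2-yl)undeca-4,6-diyn-1-yl 19-(furan-2-yl)nonadeca-5,7-diynoate (target)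
Conditions: DCC (1.2 equiv), DMAP (10 mol%), CH2Cl2, 0 °C → rt
Reagents that add atoms: none
Why: Steglich esterification activates the acid as its O-acylisourea and DMAP passes the acyl group to the unhindered primary alcohol under neutral conditions that suit both diynes and both furans.

Compound list
1 | furan | c1ccoc1 | starting material
2 | 1,11-dibromoundecane | BrCCCCCCCCCCCBr | starting material
3 | 2-lithiofuran (furan-2-yllithium) | [Li]c1ccco1 | intermediate (made once in step 1, not isolated; its THF solution feeds steps 1 and 2)
4 | 2-(11-bromoundecyl)furan | BrCCCCCCCCCCCc1ccco1 | intermediate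
5 | 1-bromo-4-chlorobutane | ClCCCCBr | starting material
6 | 2-(4-chlorobutyl)furan | ClCCCCc1ccco1 | intermediate
7 | 2-(tridec-12-yn-1-yl)furan | C#CCCCCCCCCCCCc1ccco1 | intermediate
8 | 1,26-di(furan-2-yl)hexacosa-12,14-diyne | o1cccc1CCCCCCCCCCCC#CC#CCCCCCCCCCCCc1ccco1 | intermediate
9 | methyl hex-5-ynoate | COC(=O)CCCC#C | starting material
10 | dimethyl dodeca-5,7-diynedioate | COC(=O)CCCC#CC#CCCCC(=O)OC | intermediate
11 | methyl 19-(furan-2-yl)nonadeca-5,7-diynoate | COC(=O)CCCC#CC#CCCCCCCCCCCCc1ccco1 | intermediate
12 | lithium 19-(furan-2-yl)nonadeca-5,7-diynoate | [Li+].[O-]C(=O)CCCC#CC#CCCCCCCCCCCCc1ccco1 | intermediate (formed in the flask, not isolated)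
13 | 19-(furan-2-yl)nonadeca-5,7-diynoic acid | OC(=O)CCCC#CC#CCCCCCCCCCCCc1ccco1 | intermediate
14 | 2-(hex-5-yn-1-yl)furan | C#CCCCCc1ccco1 | intermediate
15 | pent-4-yn-1-ol | OCCCC#C | starting material
16 | 5-bromopent-4-yn-1-ol | OCCCC#CBr | intermediate
17 | 11-(furan-2-yl)undeca-4,6-diyn-1-ol | OCCCC#CC#CCCCCc1ccco1 | intermediate
18 | 11-(furan-2-yl)undeca-4,6-diyn-1-yl 19-(furan-2-yl)nonadeca-5,7-diynoate | O=C(CCCC#CC#CCCCCCCCCCCCc1ccco1)OCCCC#CC#CCCCCc1ccco1 | target

Total step count: 11 steps.
Longest linear sequence: 6 steps (steps 1, 3, 4, 6, 7 and 11).

Steps most likely to fail

Step 6. The exchange may stop at a statistical mixture that holds too little of the mixed diyne. The metallacycle may also open in the other sense and erode the diyne into monoynes and triynes. Traces of terminal alkyne or moisture may deactivate the alkylidyne. The fallback abandons metathesis and sets out from 9 and 7. Compound 9 is brominated at the alkyne terminus (NBS, AgNO3 cat., acetone, rt) to methyl 6-bromohex-5-ynoate F1. F1 is then joined to 7 in a Cadiot–Chodkiewicz coupling (CuCl cat., NH2OH·HCl, 30% aq. n-BuNH2, Et2O, 0 °C, short reaction time to spare the methyl ester). This gives 11 directly, where the route is rejoined.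

Step 10. Halogen–copper exchange between the bromoalkyne and the copper acetylide may cause each partner to dimerise, at the cost of the cross-coupled diynol. The fallback sets out from 14 and 15 and needs no bromoalkyne. An aerobic oxidative heterocoupling of the two terminal alkynes is run with a fivefold excess of the cheap alcohol 15 (NiCl2·6H2O cat., CuI cat., TMEDA, air, THF, rt). The non-polar difuryl dimer, the mono-alcohol 17 and the polar diol dimer should separate easily on silica, and the route is rejoined at 17. This fallback makes no compound outside the list (F0).

Step 1. The furyllithium may substitute both ends of the dibromide, and the non-polar monobromide may prove hard to free from the excess dibromide. The fallback sets out from 1 through 3 and uses a linker whose two ends already differ. Commercial 11-bromoundecan-1-ol is added to 2.2 equiv of 3 (THF/DMPU, −78 °C → rt), the first equivalent serving only to remove the hydroxyl proton. This gives the polar, easily purified 11-(furan-2-yl)undecan-1-ol F2. An Appel reaction (CBr4, PPh3, CH2Cl2, 0 °C) then converts F2 into the bromide, and the route is rejoined at 4.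

Further compounds
F1 | step 6 | methyl 6-bromohex-5-ynoate | COC(=O)CCCC#CBr
F0 | step 10 | none | none
F2 | step 1 | 11-(furan-2-yl)undecan-1-ol | OCCCCCCCCCCCc1ccco1
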